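**Retrosynthetic overview**
1. The target is (−)-epicatechin-(4β→6)-(−)-epicatechin-(4β→6)-(−)-epicatechin. All phenols are carried as benzyl ethers and every free ring-A CH as C–Br, so the last step is a single hydrogenolysis (12 Bn, 4 Br).
2. In the lower unit, C3–OH comes from C3–B (retention). Ring C is then cut at C4–C3 and O1–C2 into an o-quinone methide on lower ring A plus a (Z)-2-arylvinylboronate (oxa-[4+2]).
3. Enabling feature: in the lower unit O1 and C4H2 sit on the adjacent ring-A carbons C8a and C4a, so O1=C8a–C4a=C4H2 is a latent o-quinone methide (an o-hydroxybenzyl alcohol). The cis C2-aryl/C3-O pair maps onto a (Z)-alkene, and the interflavan carbon C6 lies para to O1, where it is the only free CH of the bromine-capped ring-A fragment, so only the 4→6 isomer can form.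
4. The upper C4–middle C6 and middle C4–lower C6 bonds are Friedel–Crafts alkylations by C4 cations (4β by attack anti to the 2-aryl/3-acetoxy face). They are kept orthogonal by an O-leaving group (hard activation) and an S-leaving group (soft activation), with C8 bromine forcing attack at C6.
5. Ring order: rings A, B and C of the upper and middle units come intact from (−)-epicatechin; lower ring A arrives as an aromatic fragment, lower ring B with the alkene, and lower ring C is closed last.

Key step: step 16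

The enantiomer of the phosphoric acid in step 16 is chosen to expose the alkene face that gives the 2R,3R-type lower ring.

Shorthand in names: Bn4 = benzyl ethers at O5, O7, O3', O4'; β = the face opposite to the 2-aryl group of epicatechin. U = 3-O-acetyl-Bn4-6,8-dibromo-(−)-epicatechin-4β-yl (upper unit). M(X) = 3-O-acetyl-Bn4-8-bromo-(−)-epicatechin whose C6 is bonded to C4 of U and whose C4 carries X on the β face (middle unit).

**Route**

Step 1
Reactants: 1 (−)-epicatechin
Product: 2 5,7,3',4'-tetra-O-benzyl-(−)-epicatechin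
Conditions: BnBr (4.4 equiv), K2CO3, DMF, 0 °C to rt, under argon
Reagents that add atoms: benzyl bromide BrCc1ccccc1
Why: Williamson ether synthesis on the four phenols, which the weak base deprotonates selectively over the 3-OH; low temperature and exclusion of air limit base-induced epimerisation at C2.

Step 2
Reactants: 2 5,7,3',4'-tetra-O-benzyl-(−)-epicatechin
Product: 3 Bn4-4β-(2-ethoxyethoxy)epicatechin (3-OH free)
Conditions: DDQ (2 equiv), 2-ethoxyethanol (5 equiv), CH2Cl2, rt
Reagents that add atoms: 2-ethoxyethanol CCOCCO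
Why: DDQ benzylic oxidation, in which hydride abstraction from C4 gives the ring-A-stabilised cation and the alcohol adds anti to the cis 2-aryl and 3-OH groups, setting the 4β (3,4-trans) ether.

Step 3
Reactants: 3 Bn4-4β-(2-ethoxyethoxy)epicatechin
Product: 4 3-O-acetyl-Bn4-4β-(2-ethoxyethoxy)epicatechin
Conditions: Ac2O, pyridine, DMAP (cat.), CH2Cl2, rt
Reagents that add atoms: acetic anhydride CC(=O)OC(C)=O
Why: O-acylation of the secondary alcohol; the acetate later shields the α face of the C4 cations by participation and keeps the alcohol from adding to the quinone methide.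

Step 4
Reactants: 4 3-O-acetyl-Bn4-4β-(2-ethoxyethoxy)epicatechin
Product: 5 3-O-acetyl-Bn4-6,8-dibromo-4β-(2-ethoxyethoxy)epicatechin (upper-unit electrophile)
Conditions: NBS (2.2 equiv), CH2Cl2, −20 °C to 0 °C
Reagents that add atoms: N-bromosuccinimide O=C1CCC(=O)N1Br
Why: electrophilic aromatic bromination at C8 and then C6 of the trioxygenated ring A, the most electron-rich ring, which caps both nucleophilic carbons so that this unit can act only as an electrophile.

Step 5
Reactants: 4 3-O-acetyl-Bn4-4β-(2-ethoxyethoxy)epicatechin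
Product: 6 3-O-acetyl-Bn4-8-bromo-4β-(2-ethoxyethoxy)epicatechin
Conditions: NBS (1.0 equiv), CH2Cl2, −78 °C to −30 °C
Reagents that add atoms: N-bromosuccinimide O=C1CCC(=O)N1Br
Why: regioselective electrophilic monobromination at the more accessible C8, leaving C6 as the only nucleophilic ring-A carbon.

Step 6
Reactants: 6 3-O-acetyl-Bn4-8-bromo-4β-(2-ethoxyethoxy)epicatechin
Product: 7 3-O-acetyl-Bn4-8-bromo-4β-(2,6-dimethylphenylthio)epicatechin (middle-unit nucleophile)
Conditions: 2,6-dimethylbenzenethiol (3 equiv), BF3·OEt2 (0.3 equiv), CH2Cl2, −78 °C to −30 °C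
Reagents that add atoms: 2,6-dimethylbenzenethiol Cc1cccc(C)c1S
Why: Lewis-acid-mediated SN1 exchange at C4, in which the cation, bridged on the α face by the 3-acetate, is captured by the thiol on the β face; the thioether is then inert to hard Lewis acids at low temperature.

Step 7
Reactants: 5 upper-unit electrophile; 7 middle-unit nucleophile (2.5 equiv)
Product: 8 U–M(X = 2,6-dimethylphenylthio)
Conditions: TMSOTf (0.3 equiv), CH2Cl2, −78 °C to −40 °C
Reagents that add atoms: none
Why: Friedel–Crafts alkylation in which the hard silyl Lewis acid ionises only the C4–O bond of 5 and the cation is attacked anti to the 2-aryl/3-acetoxy face by C6 of 7, the only uncapped ring-A carbon present, fixing both the 4β configuration and the 4→6 connectivity.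

Step 8
Reactants: 9 3,5-bis(benzyloxy)phenol
Product: 10 4,6-bis(benzyloxy)-2-hydroxybenzaldehyde
Conditions: MgCl2, Et3N, paraformaldehyde, MeCN, reflux
Reagents that add atoms: formaldehyde (as paraformaldehyde) C=O
Why: Casnati–Skattebøl ortho-formylation, in which the magnesium phenoxide delivers formaldehyde only ortho to the hydroxyl (both ortho positions are equivalent) and a second formaldehyde oxidises the hydroxymethyl intermediate to the aldehyde.

Step 9
Reactants: 10 4,6-bis(benzyloxy)-2-hydroxybenzaldehyde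
Product: 11 4,6-bis(benzyloxy)-3-bromo-2-hydroxybenzaldehyde
Conditions: NBS (1.0 equiv), i-Pr2NH (10 mol %), CH2Cl2, 0 °C
Reagents that add atoms: N-bromosuccinimide O=C1CCC(=O)N1Br
Why: amine-catalysed ortho-bromination of a phenol, directed to C3 next to the chelated hydroxyl, which leaves the CH between the two benzyloxy groups as the only free ring position.

Step 10
Reactants: 11 4,6-bis(benzyloxy)-3-bromo-2-hydroxybenzaldehyde
Product: 12 3,5-bis(benzyloxy)-2-bromo-6-(hydroxymethyl)phenol
Conditions: NaBH4, THF/MeOH, −10 °C, short reaction time, buffered quench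
Reagents that add atoms: none
Why: hydride reduction of the aldehyde, kept cold and brief so that the electron-rich benzylic alcohol is not reduced further through its quinone methide.

Step 11
Reactants: 12 3,5-bis(benzyloxy)-2-bromo-6-(hydroxymethyl)phenol
Product: 13 bis(tert-butyldimethylsilyl) ether of 12 (aryl O–TBS and CH2O–TBS)
Conditions: TBSCl (2.5 equiv), imidazole, DMF, rt
Reagents that add atoms: tert-butyldimethylsilyl chloride CC(C)(C)[Si](C)(C)Cl
Why: silylation of both hydroxyls gives ethers that are inert to the silver-promoted coupling and are removed later by fluoride without acid.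

Step 12
Reactants: 8 U–M(X = 2,6-dimethylphenylthio); 13 bis-silyl ether (2.5 equiv)
Product: 14 U–M(X = 2,6-bis(benzyloxy)-3-bromo-4-(tert-butyldimethylsilyloxy)-5-[(tert-butyldimethylsilyloxy)methyl]phenyl)
Conditions: AgOTf (2 equiv), 2,6-di-tert-butyl-4-methylpyridine (2.5 equiv), 4 Å MS, CH2Cl2, −40 °C to 0 °C, dark
Reagents that add atoms: none
Why: thiophilic activation of the C4–S bond followed by Friedel–Crafts alkylation, in which the middle-unit C4 cation is attacked anti to the 2-aryl/3-acetoxy face (4β) by the only ring CH of 13, which lies para to the silyloxy oxygen that becomes O1.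

Step 13
Reactants: 14 bis-silyl ether of the arylated dimer
Product: 15 U–M(X = 2,6-bis(benzyloxy)-3-bromo-4-hydroxy-5-(hydroxymethyl)phenyl), the o-hydroxybenzyl alcohol
Conditions: TBAF (2.5 equiv), AcOH (2.5 equiv), THF, 0 °C; used without storage
Reagents that add atoms: none
Why: fluoride desilylation under buffered, non-acidic conditions in which the o-hydroxybenzyl alcohol does not ionise and the secondary acetates survive.

Step 14
Reactants: 16 3,4-bis(benzyloxy)benzaldehyde
Product: 17 1,2-bis(benzyloxy)-4-ethynylbenzene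
Conditions: dimethyl (1-diazo-2-oxopropyl)phosphonate, K2CO3, MeOH, rt
Reagents that add atoms: dimethyl (1-diazo-2-oxopropyl)phosphonate COP(=O)(OC)C(=[N+]=[N-])C(C)=O
Why: Seyferth–Gilbert homologation in the Ohira–Bestmann variant converts the aldehyde into the terminal alkyne under mild base.

Step 15
Reactants: 17 1,2-bis(benzyloxy)-4-ethynylbenzene
Product: 18 (Z)-2-[2-(3,4-bis(benzyloxy)phenyl)ethenyl]-4,4,5,5-tetramethyl-1,3,2-dioxaborolane
Conditions: pinacolborane (1.0 equiv), 17 (1.2 equiv), [Rh(cod)Cl]2 (1.5 mol %), P(i-Pr)3 (6 mol %), Et3N, cyclohexane, rt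
Reagents that add atoms: pinacolborane [H]B1OC(C)(C)C(C)(C)O1
Why: rhodium-catalysed trans-hydroboration of a terminal alkyne through a rhodium vinylidene, in which the alkyne hydrogen migrates and boron ends cis to the aryl group, giving the (Z)-alkenylboronate.

Step 16
Reactants: 15 o-hydroxybenzyl alcohol; 18 (Z)-alkenylboronate (3 equiv)
Product: 20 protected trimer boronate U–M(X = lower unit) whose lower unit is 5,7,3',4'-tetra-O-benzyl-8-bromo-2,3-cis-3-(pinacolboryl)flavan-6-yl in the spatial arrangement of (−)-epicatechin, via o-quinone methide 19 (not isolated)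
Conditions: 3,3'-bis(2,4,6-triisopropylphenyl)-1,1'-binaphthyl-2,2'-diyl hydrogen phosphate (10 mol %, enantiomer as required for 20), 5 Å MS, toluene, 0 °C to rt
Reagents that add atoms: none
Why: Proposed new method: the chiral acid dehydrates the o-hydroxybenzyl alcohol to o-quinone methide 19 (O1=C8a–C4a=C4H2), which stays hydrogen-bonded to the phosphate and reacts as the oxa-diene with the (Z)-alkenylboronate as 2π partner in an inverse-electron-demand hetero-Diels–Alder reaction; the closest known reaction type is the Brønsted-acid-catalysed [4+2] cycloaddition of o-quinone methides from o-hydroxybenzyl alcohols with styrenes and propenylbenzenes, and the new element is an alkenylboronate as the alkene. Ring C closes in a concerted but asynchronous [4+2] mode, with C4–C3 bonding leading and O1–C2 bonding following before any C2–C3 rotation. Regiochemistry follows the styrene polarisation: the boron-bearing carbon is the nucleophilic terminus and adds to C4, while the charge developing at C2 is stabilised by the 3,4-bis(benzyloxy)phenyl group (para-benzyloxy donation) and captured by O1. Suprafacial addition to the (Z)-alkene places aryl and boron cis on the ring (relative configuration at C2 and C3), and the absolute configuration of both carbons is set by the alkene face that the chiral phosphate pocket exposes, since the stereocentres of the upper units are too distant to matter. The step needs chemoselectivity for cycloaddition over quinone methide self-reaction and over alkenyl transfer with loss of boron; this is secured by bromine caps on every ring-A CH, benzyl ethers on all other phenols (only one quinone methide is possible), acetates on the alcohols, and the weakly Lewis-acidic pinacol boronate used in excess.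

Step 17
Reactants: 20 protected trimer boronate
Product: 21 dodeca-O-benzyl-tetrabromo trimer with three free 3-OH groups
Conditions: 30% H2O2, 2 M NaOH, THF/MeOH, 0 °C to rt
Reagents that add atoms: hydrogen peroxide OO
Why: organoborane oxidation with 1,2-migration of C3 from boron to oxygen under retention gives the cis 3-OH of the lower unit, and the same alkaline medium saponifies the two acetates.

Step 18
Reactants: 21 dodeca-O-benzyl-tetrabromo trimer
Product: 22 (−)-epicatechin-(4β→6)-(−)-epicatechin-(4β→6)-(−)-epicatechin (CNP0163146.2)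
Conditions: H2 (1 atm), Pd(OH)2/C, Et3N (5 equiv), degassed THF/MeOH/H2O, rt
Reagents that add atoms: none
Why: catalytic hydrogenolysis removes the twelve benzyl ethers and hydrodehalogenates the four aryl bromides in one operation, the amine buffering the HBr so that interflavan bonds and stereocentres are not touched.

**Compound list**
1 | (−)-epicatechin, (2R,3R)-2-(3,4-dihydroxyphenyl)chromane-3,5,7-triol | Oc1cc(O)c2c(c1)O[C@H](c1ccc(O)c(O)c1)[C@H](O)C2 | starting material
2 | 5,7,3',4'-tetra-O-benzyl-(−)-epicatechin | c7ccccc7COc1cc(OCc7ccccc7)c2c(c1)O[C@H](c6ccc(OCc7ccccc7)c(OCc7ccccc7)c6)[C@H](O)C2 | intermediate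
3 | Bn4-4β-(2-ethoxyethoxy)epicatechin (3,4-trans) | c7ccccc7COc1cc(OCc7ccccc7)c2c(c1)O[C@H](c6ccc(OCc7ccccc7)c(OCc7ccccc7)c6)[C@H](O)[C@H]2OCCOCC | intermediate
4 | 3-O-acetyl-Bn4-4β-(2-ethoxyethoxy)epicatechin | c7ccccc7COc1cc(OCc7ccccc7)c2c(c1)O[C@H](c6ccc(OCc7ccccc7)c(OCc7ccccc7)c6)[C@H](OC(C)=O)[C@H]2OCCOCC | intermediate
5 | 3-O-acetyl-Bn4-6,8-dibromo-4β-(2-ethoxyethoxy)epicatechin | c7ccccc7COc1c(Br)c(OCc7ccccc7)c2c(c1Br)O[C@H](c6ccc(OCc7ccccc7)c(OCc7ccccc7)c6)[C@H](OC(C)=O)[C@H]2OCCOCC | intermediate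
6 | 3-O-acetyl-Bn4-8-bromo-4β-(2-ethoxyethoxy)epicatechin | c7ccccc7COc1cc(OCc7ccccc7)c2c(c1Br)O[C@H](c6ccc(OCc7ccccc7)c(OCc7ccccc7)c6)[C@H](OC(C)=O)[C@H]2OCCOCC | intermediate
7 | 3-O-acetyl-Bn4-8-bromo-4β-(2,6-dimethylphenylthio)epicatechin | c7ccccc7COc1cc(OCc7ccccc7)c2c(c1Br)O[C@H](c6ccc(OCc7ccccc7)c(OCc7ccccc7)c6)[C@H](OC(C)=O)[C@H]2Sc1c(C)cccc1C | intermediate
8 | U–M(X = 2,6-dimethylphenylthio), the (4β→6) dimer thioether | c7ccccc7COc1c(Br)c(OCc7ccccc7)c2c(c1Br)O[C@H](c6ccc(OCc7ccccc7)c(OCc7ccccc7)c6)[C@H](OC(C)=O)[C@H]2c1c(OCc7ccccc7)c(Br)c2c(c1OCc7ccccc7)[C@H](Sc3c(C)cccc3C)[C@@H](OC(C)=O)[C@@H](c6ccc(OCc7ccccc7)c(OCc7ccccc7)c6)O2 | intermediate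
9 | 3,5-bis(benzyloxy)phenol | Oc1cc(OCc2ccccc2)cc(OCc2ccccc2)c1 | starting material
10 | 4,6-bis(benzyloxy)-2-hydroxybenzaldehyde | O=Cc1c(O)cc(OCc2ccccc2)cc1OCc2ccccc2 | intermediate
11 | 4,6-bis(benzyloxy)-3-bromo-2-hydroxybenzaldehyde | O=Cc1c(O)c(Br)c(OCc2ccccc2)cc1OCc2ccccc2 | intermediate
12 | 3,5-bis(benzyloxy)-2-bromo-6-(hydroxymethyl)phenol | OCc1c(O)c(Br)c(OCc2ccccc2)cc1OCc2ccccc2 | intermediate
13 | bis(tert-butyldimethylsilyl) ether of 12 | CC(C)(C)[Si](C)(C)OCc1c(O[Si](C)(C)C(C)(C)C)c(Br)c(OCc2ccccc2)cc1OCc2ccccc2 | intermediate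
14 | U–M(X = 2,6-bis(benzyloxy)-3-bromo-4-(TBS-oxy)-5-(TBS-oxymethyl)phenyl) | c7ccccc7COc1c(Br)c(OCc7ccccc7)c2c(c1Br)O[C@H](c6ccc(OCc7ccccc7)c(OCc7ccccc7)c6)[C@H](OC(C)=O)[C@H]2c1c(OCc7ccccc7)c(Br)c2c(c1OCc7ccccc7)[C@H](c3c(OCc7ccccc7)c(Br)c(O[Si](C)(C)C(C)(C)C)c(CO[Si](C)(C)C(C)(C)C)c3OCc7ccccc7)[C@@H](OC(C)=O)[C@@H](c6ccc(OCc7ccccc7)c(OCc7ccccc7)c6)O2 | intermediate
15 | U–M(X = 2,6-bis(benzyloxy)-3-bromo-4-hydroxy-5-(hydroxymethyl)phenyl), o-hydroxybenzyl alcohol | c7ccccc7COc1c(Br)c(OCc7ccccc7)c2c(c1Br)O[C@H](c6ccc(OCc7ccccc7)c(OCc7ccccc7)c6)[C@H](OC(C)=O)[C@H]2c1c(OCc7ccccc7)c(Br)c2c(c1OCc7ccccc7)[C@H](c3c(OCc7ccccc7)c(Br)c(O)c(CO)c3OCc7ccccc7)[C@@H](OC(C)=O)[C@@H](c6ccc(OCc7ccccc7)c(OCc7ccccc7)c6)O2 | intermediate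
16 | 3,4-bis(benzyloxy)benzaldehyde | O=Cc1ccc(OCc2ccccc2)c(OCc2ccccc2)c1 | starting material
17 | 1,2-bis(benzyloxy)-4-ethynylbenzene | C#Cc1ccc(OCc2ccccc2)c(OCc2ccccc2)c1 | intermediate
18 | (Z)-2-[2-(3,4-bis(benzyloxy)phenyl)ethenyl]-4,4,5,5-tetramethyl-1,3,2-dioxaborolane | CC1(C)OB(/C=C\c2ccc(OCc3ccccc3)c(OCc3ccccc3)c2)OC1(C)C | intermediate
19 | o-quinone methide of 15 (6-methylidene-cyclohexa-2,4-dienone on the lower ring A; not isolated) | c7ccccc7COc1c(Br)c(OCc7ccccc7)c2c(c1Br)O[C@H](c6ccc(OCc7ccccc7)c(OCc7ccccc7)c6)[C@H](OC(C)=O)[C@H]2c1c(OCc7ccccc7)c(Br)c2c(c1OCc7ccccc7)[C@H](C3=C(OCc7ccccc7)C(=C)C(=O)C(Br)=C3OCc7ccccc7)[C@@H](OC(C)=O)[C@@H](c6ccc(OCc7ccccc7)c(OCc7ccccc7)c6)O2 | intermediate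
20 | protected trimer boronate; lower unit 2,3-cis with 3-(pinacolboryl), (2S,3R) by the sequence rule because boron ranks below carbon, spatially as in (−)-epicatechin | c7ccccc7COc1c(Br)c(OCc7ccccc7)c2c(c1Br)O[C@H](c6ccc(OCc7ccccc7)c(OCc7ccccc7)c6)[C@H](OC(C)=O)[C@H]2c1c(OCc7ccccc7)c(Br)c2c(c1OCc7ccccc7)[C@H](c3c(OCc7ccccc7)c(Br)c4c(c3OCc7ccccc7)C[C@@H](B5OC(C)(C)C(C)(C)O5)[C@@H](c6ccc(OCc7ccccc7)c(OCc7ccccc7)c6)O4)[C@@H](OC(C)=O)[C@@H](c6ccc(OCc7ccccc7)c(OCc7ccccc7)c6)O2 | intermediate
21 | dodeca-O-benzyl-tetrabromo trimer (6,8-dibromo upper; 8-bromo middle; 8-bromo lower; three free 3-OH) | c7ccccc7COc1c(Br)c(OCc7ccccc7)c2c(c1Br)O[C@H](c6ccc(OCc7ccccc7)c(OCc7ccccc7)c6)[C@H](O)[C@H]2c1c(OCc7ccccc7)c(Br)c2c(c1OCc7ccccc7)[C@H](c3c(OCc7ccccc7)c(Br)c4c(c3OCc7ccccc7)C[C@@H](O)[C@@H](c6ccc(OCc7ccccc7)c(OCc7ccccc7)c6)O4)[C@@H](O)[C@@H](c6ccc(OCc7ccccc7)c(OCc7ccccc7)c6)O2 | intermediate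
22 | (−)-epicatechin-(4β→6)-(−)-epicatechin-(4β→6)-(−)-epicatechin | Oc1cc(O)c2c(c1)O[C@H](c1ccc(O)c(O)c1)[C@H](O)[C@H]2c1c(O)cc2c(c1O)[C@H](c1c(O)cc3c(c1O)C[C@@H](O)[C@@H](c1ccc(O)c(O)c1)O3)[C@@H](O)[C@@H](c1ccc(O)c(O)c1)O2 | target

**Step count and risks**
Total steps: 18. Longest linear sequence: 11 steps (1, 2, 3, 5, 6, 7, 12, 13, 16, 17, 18).

Step 16. The cycloaddition may run stepwise through a β-boryl benzylic cation, which would allow rotation about C2–C3 (loss of the cis relationship) or loss of boron. The chiral acid may also discriminate the alkene faces poorly, and the quinone methide may oligomerise faster than it is trapped. The fallback uses known halogen-capped Friedel–Crafts chemistry, sets out from 2 and 8, and returns at 21. Compound 2 is monobrominated at C8 (NBS, CH2Cl2, −78 °C) to give 8-bromo-5,7,3',4'-tetra-O-benzyl-(−)-epicatechin F1. Dimer 8 is then ionised with AgOTf and 2,6-di-tert-butyl-4-methylpyridine in the presence of excess F1, whose only free ring-A carbon is C6, to give the trimer diacetate with a free lower 3-OH F2. Methanolysis of the two acetates (K2CO3, MeOH/THF) gives 21. The lower-unit stereocentres then come from the chiral pool.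

Step 7. The hard Lewis acid may also ionise the C4–S bond of the nucleophile (loss of orthogonality), leading to self-condensation, and attack by the hindered, bromine-deactivated C6 may be slow. The fallback assembles the trimer skeleton from the bottom with soft activation only, sets out from 7, 13 and 5, and returns at 14 (it also bypasses step 12). Thioether 7 is ionised with AgOTf and 2,6-di-tert-butyl-4-methylpyridine in the presence of excess 13 to give 3-O-acetyl-Bn4-8-bromo-4β-[2,6-bis(benzyloxy)-3-bromo-4-(TBS-oxy)-5-(TBS-oxymethyl)phenyl]epicatechin F3, whose only free ring-A carbon is C6 and which has no leaving group at C4. Electrophile 5 is converted with 2,6-dimethylbenzenethiol and BF3·OEt2 into 3-O-acetyl-Bn4-6,8-dibromo-4β-(2,6-dimethylphenylthio)epicatechin F4. Silver-promoted ionisation of F4 in the presence of F3 then forms the upper 4β→6 bond and gives 14.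

Step 15. The Z geometry may erode, through incomplete trans-selectivity of the vinylidene pathway with an electron-rich aryl alkyne and through Z-to-E isomerisation of the product by rhodium hydride species. Any E isomer would give the 2,3-trans ring in step 16. The fallback sets out from 17 and returns at 18. Alkyne 17 is deprotonated (n-BuLi, THF, −78 °C), borylated with 2-isopropoxy-4,4,5,5-tetramethyl-1,3,2-dioxaborolane and quenched with HCl in ether to give 2-{[3,4-bis(benzyloxy)phenyl]ethynyl}-4,4,5,5-tetramethyl-1,3,2-dioxaborolane F5. Syn-hydrozirconation with Cp2Zr(H)Cl (zirconium adds to the boron-bearing carbon) and protonolysis with water, with retention, then gives 18 as the Z isomer.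

Further compounds
F1 | step 16 | 8-bromo-5,7,3',4'-tetra-O-benzyl-(−)-epicatechin | c7ccccc7COc1cc(OCc7ccccc7)c2c(c1Br)O[C@H](c6ccc(OCc7ccccc7)c(OCc7ccccc7)c6)[C@H](O)C2
F2 | step 16 | trimer diacetate: 21 with acetates on the upper and middle 3-oxygens and a free lower 3-OH | c7ccccc7COc1c(Br)c(OCc7ccccc7)c2c(c1Br)O[C@H](c6ccc(OCc7ccccc7)c(OCc7ccccc7)c6)[C@H](OC(C)=O)[C@H]2c1c(OCc7ccccc7)c(Br)c2c(c1OCc7ccccc7)[C@H](c3c(OCc7ccccc7)c(Br)c4c(c3OCc7ccccc7)C[C@@H](O)[C@@H](c6ccc(OCc7ccccc7)c(OCc7ccccc7)c6)O4)[C@@H](OC(C)=O)[C@@H](c6ccc(OCc7ccccc7)c(OCc7ccccc7)c6)O2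
F3 | step 7 | 3-O-acetyl-Bn4-8-bromo-4β-[2,6-bis(benzyloxy)-3-bromo-4-(TBS-oxy)-5-(TBS-oxymethyl)phenyl]epicatechin | c7ccccc7COc1cc(OCc7ccccc7)c2c(c1Br)O[C@H](c6ccc(OCc7ccccc7)c(OCc7ccccc7)c6)[C@H](OC(C)=O)[C@H]2c1c(OCc7ccccc7)c(Br)c(O[Si](C)(C)C(C)(C)C)c(CO[Si](C)(C)C(C)(C)C)c1OCc7ccccc7
F4 | step 7 | 3-O-acetyl-Bn4-6,8-dibromo-4β-(2,6-dimethylphenylthio)epicatechin | c7ccccc7COc1c(Br)c(OCc7ccccc7)c2c(c1Br)O[C@H](c6ccc(OCc7ccccc7)c(OCc7ccccc7)c6)[C@H](OC(C)=O)[C@H]2Sc1c(C)cccc1C
F5 | step 15 | 2-{[3,4-bis(benzyloxy)phenyl]ethynyl}-4,4,5,5-tetramethyl-1,3,2-dioxaborolane | CC1(C)OB(C#Cc2ccc(OCc3ccccc3)c(OCc3ccccc3)c2)OC1(C)C
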